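The earlier runs and the new flask were generated by integration with constants of no real substance; scatter was added.

Turning target into isomer leaves the sum of the two unchanged, so the sum and the ratio can be read apart.

| setting | Tuesday's | Wednesday's | flask |
|---|---|---|---|
| substrate | 1.1 M | 1.1 M | 1.1 M |
| partner | 0.99 M | 0.99 M | 0.990 M |
| precatalyst | 110 mM | 240 mM | 160 mM |
| remark | run made earlier | run made earlier |  |
| time |  |  | 12 h |

| run | time / h | target / % | isomer of the product / % |
|---|---|---|---|
| Tuesday's | 1.00 | 24.6 | 9.3 |
| Tuesday's | 2.00 | 34.7 | 11.9 |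
| Tuesday's | 3.00 | 36.9 | 16.1 |
| Tuesday's | 5.00 | 40.4 | 19.5 |
| Tuesday's | 8.00 | 38.2 | 22.7 |
| Tuesday's | 15.0 | 35.7 | 25.4 |
| Wednesday's | 2.50 | 33.7 | 13.4 |
| Wednesday's | 5.00 | 36.1 | 20.0 |
| Wednesday's | 8.00 | 38.9 | 24.5 |
| Wednesday's | 10.0 | 36.2 | 26.5 |
| Wednesday's | 12.0 | 33.7 | 27.8 |
| Wednesday's | 15.0 | 33.6 | 28.8 |

(scatter of a reading: 1 percentage point)

- a reading or a percentage of target counts all its forms, free or not

- ratio of target to isomer of the product at 1.5 min
- ratio of target to isomer of the product at 12 h

Does the sum still move late in Tuesday's run? The readings do not show it: 60.9 % at 8.00 h, 61.1 % at 15.0 h.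

And the ratio over those hours? In Tuesday's run it falls from 1.68 to 1.41, so the readings look like target turning into isomer at a standing sum.

What, then, is the ratio before that exchange counts? Tuesday's earliest reading gives 2.65. Call this the first-hand ratio, target over isomer as the two first appear, the selectivity factor of kinetic control. It carries about ±0.284 from the scatter.

But that reading comes later than 1.5 min; has the ratio not drifted already? Perhaps. Wednesday's first reading, at 2.50 h, is 2.51, lower. So for the flask at 1.5 min I commit to the first-hand ratio, if anything a little above it.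

And at 12 h? Between its two readings, Tuesday's run interpolates to 1.52, while Wednesday's, with more precatalyst, reads 1.21, lower. Placing the flask's 160 mM on a straight line between them, my own reckoning gives 1.40.

The forecast says 3 and 1.4, holding that “The isomer therefore forms directly alongside the target”.

The flask gives 2.83 at 1.5 min and 1.40 at 12 h.

    crystals ⇌ target, rate k1*(cs1 - [target]) while solid is left; crystals form when [target] > cs1 (solubility = 0.900 M, k = 0.0290 min⁻¹)
    target + catalyst ⇌ isomer of the product + catalyst, rate k2*[catalyst]*[target] forward; the back reaction follows from the equilibrium constant (k = 0.0160 L mol⁻¹ min⁻¹)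
    precatalyst ⇌ catalyst (K = 0.570, k = 0.00120 min⁻¹)
    substrate + partner ⇌ target (K = 3.00 L mol⁻¹, k = 0.00680 L mol⁻¹ min⁻¹)
    substrate + partner ⇌ isomer of the product (K = 2.50 L mol⁻¹, k = 0.00240 L mol⁻¹ min⁻¹)

In the flask, of the turnover up to 12 h, half of that from substrate and partner to target is done by 0.760 h, earlier than half of that from precatalyst to catalyst, at 3.05 h. At 12 h the flask stands 1.25 below the first-hand ratio read from Tuesday's run. The neighbouring flask with 0.064 M of precatalyst gives 2.83 at 1.5 min and 1.54 at 12 h, which is 1.10 below that ratio.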